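All runs are simulated for an exercise, and the scatter is random.

You cannot get the south flask's solid substrate into solution at once or without limit: its solid falls fast and then crawls, and that leaves you two things to read.

| flask | solid substrate | reagent | remark | time |
|---|---|---|---|---|
| south | 1 M | 0.90 M | the very flask that is asked about, followed so far |  |
| south-east | 0.50 M | 0.90 M | run made earlier |  |
| flask | 1.0 M | 0.900 M |  | 8.0 min |

| run | time / min | solid substrate / % | single product / % |
|---|---|---|---|
| south | 0.250 | 78.4 | 0 |
| south | 0.667 | 67.7 | 0.3 |
| south | 1.33 | 62.4 | 1.6 |
| south | 3.00 | 57.6 | 4.1 |
| south-east | 0.417 | 45.0 | 1.4 |
| south-east | 1.00 | 26.3 | 2.3 |
| south-east | 2.00 | 19.0 | 4.4 |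
| south-east | 3.00 | 14.6 | 7.4 |

(scatter of a reading: 0.5 percentage points)

* how much solid substrate there is at 8.0 min, in percent of the solid substrate charged (only what is still solid)
* how much single product there is at 8.0 min, in percent of the solid substrate charged
* how much other mono adduct there is at 8.0 min, in percent of the solid substrate charged
* how much double product there is at 8.0 min, in percent of the solid substrate charged

- what was read earlier has a scatter of 0.5 percentage points, one standard deviation
- at the start none of the solid substrate is in solution
- a reading or a percentage of single product counts all its forms, free or not

The last two south readings give a slow loss of 0.0287 M/min, and running that line back to the start gives a dissolved load of 0.338 M. Fold both with the time into 0.681, the turnover number (a Damköhler number), which says how many dissolved loads reaction carries off in the asked time at the early rate. Your solid is then the charge less the load times one plus the turnover, 43.2% for this flask. To test whether that is enough, put the same load and loss on the south-east charge at its last reading: you get 15.2% against the 14.6% read, so the charge is carried properly, though your line runs on well past 3.00 min, where the south readings stop.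

The forecast gives 45% solid substrate (range 38% to 50%), which holds your figure, 10% single product, and 6% and 6% of the other two, “split roughly evenly as a guess”.

The flask gives 49.9% solid substrate, 5.59% single product, 2.06% other mono adduct and 5.87% double product, so single product falls below the forecast's low end of 7%, while the other three lie inside their ranges.

    starting material + reagent ⇌ single product (K = 0.400 /M, k = 0.00110 /M/s)
    starting material + reagent → other mono adduct (k = 2.80 × 10⁻⁴ /M/s)
    reagent + single product → double product (k = 0.00290 /M/s)
    reagent + other mono adduct → double product (k = 0.00370 /M/s)
    solid substrate ⇌ starting material, rate k5*(cs5 - [starting material]) while solid is left; crystals form when [starting material] > cs5 (solubility = 0.370 M, k = 0.0540 /s)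
    crystals ⇌ single product, rate k6*(cs6 - [single product]) while solid is left; crystals form when [single product] > cs6 (solubility = 0.770 M, k = 0.0530 /s)

Its three products amount to a turnover of 0.400, below your 0.681. Solid substrate remains in this flask mainly because of the low solubility of starting material: the same flask without that limit ends at 0% solid rather than 49.9%. With 0.36 M of reagent, scaling the turnover by the reagent gives 0.272 and so 57.0% solid; that flask computes to 57.9%.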